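Teal and blue are the runs I have, and from them I must rank the new flasks by the share of ring in all that became ring or open dimer (the selectivity).

| flask | substrate | remark | time |
|---|---|---|---|
| teal | 0.083 M | run made earlier |  |
| blue | 1.2 M | run made earlier |  |
| oak | 0.20 M |  | 10 h |
| elm | 0.60 M |  | 10 h |
| maple | 0.060 M |  | 10 h |
| birch | 0.12 M |  | 10 h |
| alder | 0.80 M |  | 10 h |

| run | time / h | ring / % | open dimer / % |
|---|---|---|---|
| teal | 0.833 | 4.3 | 8.2 |
| teal | 2.00 | 9.0 | 16.2 |
| teal | 4.00 | 15.3 | 25.4 |
| teal | 10.0 | 26.0 | 38.4 |
| blue | 0.833 | 2.6 | 55.0 |
| blue | 2.00 | 4.9 | 71.9 |
| blue | 4.00 | 5.8 | 80.4 |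
| blue | 10.0 | 7.7 | 86.6 |

(readings scatter by 0.3 percentage points)

- ranking by share of ring in all that became ring or open dimer, from high to low, at 10 h (oak / elm / maple / birch / alder)
- the share of ring in all that became ring or open dimer of the flask you put first, at 10 h
- the share of ring in all that became ring or open dimer of the flask you put last, at 10 h

- percent here means substrate units held: one open dimer counts as two
- a reading or a percentage of ring counts all its forms, free or not

I can turn two settings. The first is the charge of substrate. Open dimer takes two substrate at each turn, so by hand the ratio of ring to open dimer at one time falls as the charge rises. At 10 h that ratio reads 0.677 in teal and 0.0889 in blue. I draw a straight line through them on logarithmic axes: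

n = ln(ratio in teal / ratio in blue) / ln(charge in blue / charge in teal) = 0.760

c(even) = c(substrate, teal) × (ratio in teal)^(1/n) = 0.0497 M

This even charge, the substrate charged at which the line puts ring and open dimer equal at 10 h, is a reading from scattered runs and lies below teal's charge, and the rule, at that time and on that line, is:

ring / open dimer = (c(even) / c(substrate))^n

My reckoning gives maple, whose charge is smaller than that of the other new flasks, a share of 46.4%. It gives alder, whose charge is larger than that of the other new flasks, 10.8%.

The second setting is time. Teal's share goes from 34.4% at 0.833 h to 40.4% at 10.0 h, a move of 6 percentage points. That is less than the 32 points between teal and blue at 10 h.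

The forecast ranks maple > birch > oak > elm > alder, with 48% first (45% to 51%) and 11.2% last (10% to 12.8%), on the ground that “Ring share should therefore fall steadily as concentration rises”.

The flask gives maple > birch > oak > elm > alder, with maple at 46.9% and alder at 10.6%.

    substrate ⇌ ring (K = 1.90, k = 0.0540 h⁻¹)
    substrate + ring ⇌ idle adduct, settled at all times (K = 2.50 M⁻¹)
    2 substrate → open dimer (k = 0.670 M⁻¹ h⁻¹)

A reading of ring counts idle adduct too, so teal and blue carried it into the even charge. Maple holds 3.07% as idle adduct at 10.0 h, each adduct counted as two in that percentage, beside a ring of 28.2% with all its forms counted. For a neighbour of maple charged with 0.015 M, below teal's charge, the even charge gives a share of 71.3% at 10 h, and that neighbour gives 75.4%.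

The runs were generated by integration with constants of no real substance; noise was put on by code.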